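**Assumption:** the target has no stereogenic centre (it is achiral), so "single enantiomer" is read as the single (2E,6E) geometric isomer drawn; both alkene geometries are bought with (2E,6E)-farnesol and never touched.

## Retrosynthetic overview

1. Target ⇒ cut the aryl O–CH2 allyl ether: catechol phthalide 5 + hydrated farnesyl bromide 11 (acidity-controlled O-alkylation of the phenol para to the lactone C=O).
2. 5 ⇒ methylenedioxy phthalide 4 (BCl3 unmasking of the catechol).
3. 4 ⇒ benzodioxole acid 3 + formaldehyde, by a proposed new Rh(III) carboxylate-directed C–H hydroxymethylation/lactonization (the key ring-forming step).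
4. 11 ⇒ (2E,6E)-farnesol by terminal bromohydrin → epoxide → hydride opening → allylic bromide.
5. Ring order: benzene ring purchased → temporary dioxole (step 1) → γ-lactone (step 3) → dioxole removed (step 4).

## Route

**Step 1**
Reactants: 1, methyl 3,4-dihydroxy-5-methoxybenzoate (methyl 3-O-methylgallate)
Product: 2, methyl 7-methoxy-1,3-benzodioxole-5-carboxylate
Conditions: CH2Br2, Cs2CO3, DMF, 100 °C
Reagents that add atoms: dibromomethane, BrCBr
Why: Double Williamson etherification (catechol methylenation) closes the five-membered dioxole on the only vicinal diol; the ester and OMe are inert.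

**Step 2**
Reactants: 2, methyl 7-methoxy-1,3-benzodioxole-5-carboxylate
Product: 3, 7-methoxy-1,3-benzodioxole-5-carboxylic acid
Conditions: LiOH·H2O, THF/MeOH/H2O, 50 °C; then 1 M HCl
Reagents that add atoms: lithium hydroxide, [Li+].[OH-] (water, O)
Why: Ordinary ester saponification; the methylenedioxy acetal and aryl methyl ether are stable to aqueous base.

**Step 3 (proposed new step)**
Reactants: 3, 7-methoxy-1,3-benzodioxole-5-carboxylic acid
Product: 4, 6-methoxy-4,5-(methylenedioxy)isobenzofuran-1(3H)-one (6-methoxy-4,5-methylenedioxyphthalide)
Conditions: [Cp*RhCl2]2 (2.5 mol%), AgSbF6 (10 mol%), NaOAc (30 mol%), (CH2O)n (3 equiv), 1,4-dioxane, 110 °C, sealed tube; acidic work-up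
Reagents that add atoms: paraformaldehyde (as formaldehyde), C=O
Why: Proposed new method: carboxylate-directed Rh(III) C–H hydroxymethylation/lactonization with formaldehyde — acetate-assisted concerted metalation–deprotonation should give the five-membered rhodacycle at C4–H (the C–H between CO2H and the tied-back dioxole oxygen is less hindered than C6–H, which is shielded by the in-plane OMe, and Cp*Rh(III) is known to favour the C–H next to a methylenedioxy oxygen), formaldehyde inserts into the aryl–Rh bond, and protonolysis/lactonization of the Rh alkoxide releases the phthalide and regenerates the Rh(III) carboxylate with no oxidant, while the product has no directing group left and cannot react twice; the closest known reaction types are the Rh(III)-catalysed coupling of benzoic acids with aryl or activated aldehydes to 3-substituted phthalides and the Pd(II)-catalysed ortho-alkylation/lactonization of benzoic acids with CH2Br2, and the untested part is formaldehyde as the C1 partner with dioxole-controlled site selection on a trioxygenated acid.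

**Step 4**
Reactants: 4, 6-methoxy-4,5-(methylenedioxy)isobenzofuran-1(3H)-one
Product: 5, 4,5-dihydroxy-6-methoxyisobenzofuran-1(3H)-one
Conditions: BCl3 (3 equiv), CH2Cl2, −78 → 0 °C; then MeOH, H2O
Reagents that add atoms: none
Why: Lewis-acid cleavage of the methylenedioxy acetal by BCl3 is much faster than cleavage of a non-chelated aryl methyl ether, and the lactone is inert, so only the catechol is unmasked.

**Step 5**
Reactants: 6, (2E,6E)-farnesol
Product: 7, (2E,6E)-farnesyl acetate
Conditions: Ac2O, pyridine, DMAP (cat.), CH2Cl2, 0 °C → rt
Reagents that add atoms: acetic anhydride, CC(=O)OC(C)=O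
Why: Standard O-acetylation; the acetate deactivates the 2,3-alkene toward the electrophile used in the next step.

**Step 6**
Reactants: 7, (2E,6E)-farnesyl acetate
Product: 8, (2E,6E)-10-bromo-11-hydroxy-3,7,11-trimethyldodeca-2,6-dien-1-yl acetate (racemic at C10)
Conditions: NBS (1.1 equiv), THF/H2O, 0 °C
Reagents that add atoms: N-bromosuccinimide, O=C1CCC(=O)N1Br; water, O
Why: van Tamelen-type terminal-selective bromohydrin formation — the most electron-rich, least hindered terminal alkene forms the bromonium and water opens it at the tertiary carbon (Markovnikov); the new C10 centre is racemic and is erased in step 8.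

**Step 7**
Reactants: 8, the bromohydrin acetate
Product: 9, (2E,6E)-10,11-epoxy-3,7,11-trimethyldodeca-2,6-dien-1-ol (racemic 10,11-epoxyfarnesol)
Conditions: K2CO3, MeOH, rt
Reagents that add atoms: none
Why: Intramolecular Williamson closure of the bromohydrin to the epoxide, with methanolysis of the acetate in the same pot; the alkenes are untouched.

**Step 8**
Reactants: 9, racemic 10,11-epoxyfarnesol
Product: 10, (2E,6E)-3,7,11-trimethyldodeca-2,6-diene-1,11-diol
Conditions: LiAlH4, THF, 0 → 60 °C; Fieser work-up
Reagents that add atoms: none
Why: SN2 hydride opening of the trisubstituted epoxide at the less substituted carbon (C10) gives the tertiary C11 alcohol and removes the only stereocentre; isolated trisubstituted alkenes and the allylic alkoxide are inert.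

**Step 9**
Reactants: 10, (2E,6E)-3,7,11-trimethyldodeca-2,6-diene-1,11-diol
Product: 11, (6E,10E)-12-bromo-2,6,10-trimethyldodeca-6,10-dien-2-ol (used crude)
Conditions: MsCl, Et3N, THF, −45 °C; then LiBr, THF, 0 °C
Reagents that add atoms: lithium bromide, [Li+].[Br-]
Why: The primary allylic OH is mesylated selectively over the hindered tertiary OH at low temperature, and SN2 displacement by bromide proceeds without allylic transposition, so E geometry is retained.

**Step 10**
Reactants: 5, 4,5-dihydroxy-6-methoxyisobenzofuran-1(3H)-one; 11, the allylic bromide
Product: 12, 4-hydroxy-5-{[(2E,6E)-11-hydroxy-3,7,11-trimethyldodeca-2,6-dien-1-yl]oxy}-6-methoxyisobenzofuran-1(3H)-one (Farnesylemefuranone E)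
Conditions: Li2CO3 (1.5 equiv), DMF, 45 °C, N2
Reagents that add atoms: none
Why: Acidity-controlled Williamson O-alkylation — the 5-OH is para to the lactone carbonyl and clearly the more acidic phenol, so weak base forms only that phenoxide (the same selectivity as 4-O-alkylation of gallates and 5-hydroxyvanillin); the tertiary alcohol and lactone do not react.

## Compound list

1 | methyl 3,4-dihydroxy-5-methoxybenzoate | COC(=O)c1cc(O)c(O)c(OC)c1 | starting material
2 | methyl 7-methoxy-1,3-benzodioxole-5-carboxylate | COC(=O)c1cc(OC)c2OCOc2c1 | intermediate
3 | 7-methoxy-1,3-benzodioxole-5-carboxylic acid | OC(=O)c1cc(OC)c2OCOc2c1 | intermediate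
4 | 6-methoxy-4,5-(methylenedioxy)isobenzofuran-1(3H)-one | O=C1OCc2c3OCOc3c(OC)cc12 | intermediate
5 | 4,5-dihydroxy-6-methoxyisobenzofuran-1(3H)-one | O=C1OCc2c(O)c(O)c(OC)cc12 | intermediate
6 | (2E,6E)-farnesol | OC/C=C(\C)CC/C=C(\C)CCC=C(C)C | starting material
7 | (2E,6E)-farnesyl acetate | CC(=O)OC/C=C(\C)CC/C=C(\C)CCC=C(C)C | intermediate
8 | (2E,6E)-10-bromo-11-hydroxy-3,7,11-trimethyldodeca-2,6-dien-1-yl acetate (racemic) | CC(=O)OC/C=C(\C)CC/C=C(\C)CCC(Br)C(C)(C)O | intermediate
9 | (2E,6E)-10,11-epoxy-3,7,11-trimethyldodeca-2,6-dien-1-ol (racemic) | OC/C=C(\C)CC/C=C(\C)CCC1OC1(C)C | intermediate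
10 | (2E,6E)-3,7,11-trimethyldodeca-2,6-diene-1,11-diol | OC/C=C(\C)CC/C=C(\C)CCCC(C)(C)O | intermediate
11 | (6E,10E)-12-bromo-2,6,10-trimethyldodeca-6,10-dien-2-ol | BrC/C=C(\C)CC/C=C(\C)CCCC(C)(C)O | intermediate
12 | Farnesylemefuranone E | COc1cc2c(c(O)c1OC/C=C(\C)CC/C=C(\C)CCCC(C)(C)O)COC2=O | target

## Summary

Total steps: 10. Longest linear sequence: 6 (steps 5 → 10; the aromatic branch is 4 steps plus the coupling).

Three steps most likely to fail, each with a fallback:

1. **Step 3 (proposed new Rh hydroxymethylation/lactonization).** Risks are formaldehyde decarbonylation, low turnover, or C4/C6 mixtures. Fallback, all known chemistry and phenol-directed instead of carboxylate-directed: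
   - selective 4-O-benzylation of 1 (BnBr, Li2CO3, DMF);
   - Casiraghi–Skattebøl ortho-formylation (MgCl2, Et3N, (CH2O)n), where the only position ortho to the free OH is the required one;
   - NaBH4 reduction with spontaneous lactonization to 5-benzyloxy-4-hydroxy-6-methoxyphthalide;
   - H2, Pd/C to give 5.

2. **Step 10 (regioselective mono-O-alkylation of the catechol).** Risks are the 4-O isomer or bis-alkylation. Fallback, a regiodefined protecting-group route: take 5-benzyloxy-4-hydroxy-6-methoxyphthalide from the fallback above, protect the 4-OH as its MOM ether, hydrogenolyse the benzyl group, alkylate the single free 5-OH with 11 (K2CO3, DMF), and remove the MOM group with mild acid (PPTS, t-BuOH).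

3. **Step 4 (BCl3 demethylenation).** Risks are incomplete cleavage or loss of the adjacent OMe. Fallback: change the catechol protection rather than the Lewis acid — carry the catechol as the 2,2-diphenyl-1,3-benzodioxole (Ph2CCl2 ketal of 1, still a tied-back dioxole for step 3) and unmask by hydrogenolysis (H2, Pd/C), which touches neither the OMe nor the lactone.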